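The only stereocentre of the target is C8, the oxirane carbon that carries the benzene ring, the ring oxygen and two oxygenated CH2 arms (C9 in the oxirane, C10 as acetate). Because both arms are CH2–X, C8 is traced back to an achiral 2-aryl-1,3-dichloropropan-2-ol, made in one C–C step from an aryl Grignard reagent and 1,3-dichloroacetone and already carrying the angelate and the isovalerate. An engineered halohydrin dehalogenase closes the tertiary hydroxyl onto one of the two enantiotopic CH2Cl groups, which forms the oxirane and fixes C8 in one operation. Acetate then opens that oxirane at CH2 and the alkoxide recloses on the remaining CH2Cl, giving the target.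

Key step: step 7

Remark: C8 is the quaternary oxirane carbon, C9 the oxirane CH2 and C10 the acetoxymethyl carbon; the arrangement at C8 is the same in 13 and 15, and the descriptor changes from S to R only because the CIP ranking of the two CH2 arms changes.

Step 1
Reactants: 1 4-bromo-3-hydroxybenzoic acid
Product: 2 2-bromo-5-(hydroxymethyl)phenol
Conditions: BH3·THF, THF, 0 → 25 °C; MeOH quench
Reagents that add atoms: none
Why: Borane reduction of a carboxylic acid proceeds through the acyloxyborane and leaves the aryl bromide alone, while the phenol is only held as a borate that is hydrolysed on work-up.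

Step 2
Reactants: 2 2-bromo-5-(hydroxymethyl)phenol
Product: 3 1-bromo-2-(tert-butyldimethylsilyloxy)-4-[(tert-butyldimethylsilyloxy)methyl]benzene
Conditions: TBSCl, imidazole, DMF, 25 °C
Reagents that add atoms: tert-butyldimethylsilyl chloride CC(C)(C)[Si](C)(C)Cl
Why: Imidazole-promoted silylation masks both acidic hydroxyls as silyl ethers that tolerate the organomagnesium step and can later be removed without base.

Step 3
Reactants: 3 1-bromo-2-(tert-butyldimethylsilyloxy)-4-[(tert-butyldimethylsilyloxy)methyl]benzene, 4 1,3-dichloroacetone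
Product: 6 2-{2-(tert-butyldimethylsilyloxy)-4-[(tert-butyldimethylsilyloxy)methyl]phenyl}-1,3-dichloropropan-2-ol, via arylmagnesium bromide 5 (not isolated)
Conditions: Mg, LiCl, THF, 25 °C; then added to 4, THF, −78 °C; AcOH, −78 °C
Reagents that add atoms: 1,3-dichloroacetone (4) ClCC(=O)CCl
Why: Grignard addition of the aryl reagent to the strongly electrophilic ketone forms the aryl–C8 bond, and inverse addition with a cold acidic quench should keep the magnesium alkoxide from closing onto a CH2Cl arm; the two arms are identical, so no stereocentre arises.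

Step 4
Reactants: 6 2-{2-(tert-butyldimethylsilyloxy)-4-[(tert-butyldimethylsilyloxy)methyl]phenyl}-1,3-dichloropropan-2-ol
Product: 7 2-(1,3-dichloro-2-hydroxypropan-2-yl)-5-(hydroxymethyl)phenol
Conditions: Bu4NF, AcOH, THF, 0 → 25 °C
Reagents that add atoms: none
Why: Fluoride desilylation buffered with acetic acid cleaves both Si–O bonds, while the medium stays too weakly basic to close the chlorohydrin or to let a phenoxide attack a CH2Cl group.

Step 5
Reactants: 7 2-(1,3-dichloro-2-hydroxypropan-2-yl)-5-(hydroxymethyl)phenol, 8 isovaleric acid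
Product: 9 [4-(1,3-dichloro-2-hydroxypropan-2-yl)-3-hydroxyphenyl]methyl 3-methylbutanoate
Conditions: immobilised Candida antarctica lipase B, 4 Å sieves, MTBE, 40 °C
Reagents that add atoms: isovaleric acid (8) CC(C)CC(=O)O
Why: Lipase-catalysed esterification acylates only the unhindered primary benzylic hydroxyl, since the serine hydrolase accepts neither phenols nor tertiary alcohols, so the three hydroxyls are told apart without a protecting group.

Step 6
Reactants: 9 [4-(1,3-dichloro-2-hydroxypropan-2-yl)-3-hydroxyphenyl]methyl 3-methylbutanoate, 10 angelic acid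
Product: 12 2-(1,3-dichloro-2-hydroxypropan-2-yl)-5-{[(3-methylbutanoyl)oxy]methyl}phenyl (2Z)-2-methylbut-2-enoate, via mixed anhydride 11 (not isolated)
Conditions: 10, 2,4,6-Cl3C6H2COCl, Et3N, toluene, 0 °C; then 9, 0 → 25 °C
Reagents that add atoms: angelic acid (10) C/C=C(/C)C(=O)O
Why: Yamaguchi esterification lets the phenoxide attack the less hindered angeloyl carbonyl of the preformed mixed anhydride at low temperature and without a nucleophilic catalyst, which should keep the Z double bond from isomerising, while the hindered tertiary hydroxyl stays free; the phenol has to be capped here because a free ortho phenol would later open the oxirane.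

Step 7
Reactants: 12 2-(1,3-dichloro-2-hydroxypropan-2-yl)-5-{[(3-methylbutanoyl)oxy]methyl}phenyl (2Z)-2-methylbut-2-enoate
Product: 13 2-[(2S)-2-(chloromethyl)oxiran-2-yl]-5-{[(3-methylbutanoyl)oxy]methyl}phenyl (2Z)-2-methylbut-2-enoate
Conditions: engineered HheC-type halohydrin dehalogenase (purified), KH2PO4/K2HPO4 buffer pH 7.2, n-heptane/MTBE overlay, 25 °C
Reagents that add atoms: none
Why: Proposed new method: the tertiary hydroxyl of 12 is held by the serine–tyrosine pair of the active site, the arginine-activated tyrosinate takes its proton, and the oxygen displaces chloride from the CH2Cl arm lying in the halide pocket in an intramolecular SN2 reaction; the closest known reaction type is the halohydrin dehalogenase closure of prochiral 1,3-dichloropropan-2-ol to epichlorohydrin and of tertiary chlorohydrins to 2,2-disubstituted oxiranes, which has not been shown for a 2-aryl tertiary dichlorohydrin, hence the engineered variant. The oxirane closes in the 3-exo-tet mode. C8 becomes stereogenic because only one of its two enantiotopic CH2Cl arms is attacked; the choice is made by the enzyme pocket alone (catalyst control), and displacement at the pro-R arm gives the S oxirane. The step needs enantiotopic-group selectivity and inert esters: the substrate offers one hydroxyl anchor and C8 substituents of very different size (a flat ortho-acyloxy aryl ring against two small CH2Cl groups), so a pocket that fixes the aryl ring can place only one arm in the halide site, and near-neutral buffer with purified enzyme should spare both esters and keep the non-enzymatic closure slow. Reopening by chloride, which would return achiral 12 and erode the selectivity, is limited by extraction of 13 into the organic layer as it forms.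

Step 8
Reactants: 13 2-[(2S)-2-(chloromethyl)oxiran-2-yl]-5-{[(3-methylbutanoyl)oxy]methyl}phenyl (2Z)-2-methylbut-2-enoate
Product: 15 2-[(2R)-2-[(acetyloxy)methyl]oxiran-2-yl]-5-{[(3-methylbutanoyl)oxy]methyl}phenyl (2Z)-2-methylbut-2-enoate, via cesium chlorohydrin alkoxide 14 (not isolated)
Conditions: CsOAc, DMF, 4 Å sieves, 45 °C
Reagents that add atoms: cesium acetate CC(=O)[O-].[Cs+]
Why: Acetate opens the oxirane at its unsubstituted CH2 by SN2 attack and the tertiary alkoxide 14 closes at once on the remaining CH2Cl in the 3-exo-tet mode (nucleophile-induced oxirane transposition, as known for epichlorohydrins and carboxylates); no bond to C8 is broken, so its arrangement is kept, direct displacement at the neopentyl-like CH2Cl is too slow to compete, and CsCl precipitates from DMF, which limits chloride return.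

Compound list
1 | 4-bromo-3-hydroxybenzoic acid | OC(=O)c1ccc(Br)c(O)c1 | starting material
2 | 2-bromo-5-(hydroxymethyl)phenol | OCc1ccc(Br)c(O)c1 | intermediate
3 | 1-bromo-2-(tert-butyldimethylsilyloxy)-4-[(tert-butyldimethylsilyloxy)methyl]benzene | CC(C)(C)[Si](C)(C)OCc1ccc(Br)c(O[Si](C)(C)C(C)(C)C)c1 | intermediate
4 | 1,3-dichloroacetone | ClCC(=O)CCl | starting material
5 | {2-(tert-butyldimethylsilyloxy)-4-[(tert-butyldimethylsilyloxy)methyl]phenyl}magnesium bromide | CC(C)(C)[Si](C)(C)OCc1ccc([Mg]Br)c(O[Si](C)(C)C(C)(C)C)c1 | intermediate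
6 | 2-{2-(tert-butyldimethylsilyloxy)-4-[(tert-butyldimethylsilyloxy)methyl]phenyl}-1,3-dichloropropan-2-ol | CC(C)(C)[Si](C)(C)OCc1ccc(C(O)(CCl)CCl)c(O[Si](C)(C)C(C)(C)C)c1 | intermediate
7 | 2-(1,3-dichloro-2-hydroxypropan-2-yl)-5-(hydroxymethyl)phenol | OCc1ccc(C(O)(CCl)CCl)c(O)c1 | intermediate
8 | isovaleric acid (3-methylbutanoic acid) | CC(C)CC(=O)O | starting material
9 | [4-(1,3-dichloro-2-hydroxypropan-2-yl)-3-hydroxyphenyl]methyl 3-methylbutanoate | CC(C)CC(=O)OCc1ccc(C(O)(CCl)CCl)c(O)c1 | intermediate
10 | angelic acid ((2Z)-2-methylbut-2-enoic acid) | C/C=C(/C)C(=O)O | starting material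
11 | (2Z)-2-methylbut-2-enoic 2,4,6-trichlorobenzoic anhydride | C/C=C(/C)C(=O)OC(=O)c1c(Cl)cc(Cl)cc1Cl | intermediate
12 | 2-(1,3-dichloro-2-hydroxypropan-2-yl)-5-{[(3-methylbutanoyl)oxy]methyl}phenyl (2Z)-2-methylbut-2-enoate (achiral) | C/C=C(/C)C(=O)Oc1cc(COC(=O)CC(C)C)ccc1C(O)(CCl)CCl | intermediate
13 | 2-[(2S)-2-(chloromethyl)oxiran-2-yl]-5-{[(3-methylbutanoyl)oxy]methyl}phenyl (2Z)-2-methylbut-2-enoate | C/C=C(/C)C(=O)Oc1cc(COC(=O)CC(C)C)ccc1[C@]1(CO1)CCl | intermediate
14 | cesium (2S)-1-(acetyloxy)-3-chloro-2-(2-{[(2Z)-2-methylbut-2-enoyl]oxy}-4-{[(3-methylbutanoyl)oxy]methyl}phenyl)propan-2-olate | C/C=C(/C)C(=O)Oc1cc(COC(=O)CC(C)C)ccc1[C@]([O-])(COC(C)=O)CCl.[Cs+] | intermediate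
15 | 2-[(2R)-2-[(acetyloxy)methyl]oxiran-2-yl]-5-{[(3-methylbutanoyl)oxy]methyl}phenyl (2Z)-2-methylbut-2-enoate | C/C=C(/C)C(=O)Oc1cc(COC(=O)CC(C)C)ccc1[C@]1(COC(C)=O)CO1 | target

Total step count: 8. Longest linear sequence: 8 steps (1 to 15).

Steps most likely to fail

Step 7. No enzyme variant may turn over the bulky, poorly water-soluble diester, the selection between the two CH2Cl arms may be weak, or slow non-enzymatic closure and chloride-driven reopening may erode it. The fallback uses known chemistry only, sets out from 2 and comes back at 15. Lipase-catalysed esterification of 2 with isovaleric acid 8 (as in step 5) should give (4-bromo-3-hydroxyphenyl)methyl 3-methylbutanoate F1. Yamaguchi angeloylation (as in step 6) then gives 2-bromo-5-{[(3-methylbutanoyl)oxy]methyl}phenyl (2Z)-2-methylbut-2-enoate F2. Stille coupling with 2-(tributylstannyl)prop-2-en-1-ol (Pd(PPh3)4, CuI, DMF, 60 °C) gives the 2-aryl allylic alcohol 2-(3-hydroxyprop-1-en-2-yl)-5-{[(3-methylbutanoyl)oxy]methyl}phenyl (2Z)-2-methylbut-2-enoate F3. Sharpless asymmetric epoxidation (Ti(OiPr)4, L-(+)-diethyl tartrate, t-BuOOH, 4 Å sieves, CH2Cl2, −20 °C) should deliver oxygen to the face that gives 2-[(2S)-2-(hydroxymethyl)oxiran-2-yl]-5-{[(3-methylbutanoyl)oxy]methyl}phenyl (2Z)-2-methylbut-2-enoate F4, the stereocentre being set by the tartrate. Acetylation (Ac2O, pyridine, 0 °C) gives 15, whose descriptor is R only through the priority change.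

Step 8. The transient tertiary alkoxide may take the angeloyl group from the neighbouring phenol oxygen through a six-membered transition state instead of closing the oxirane, and dissolved chloride may reopen 13 reversibly and scramble C8. The fallback sets out from 13 and comes back at 15. The oxirane is opened with acetic acid under acetate catalysis (CsOAc, AcOH, DMF, 50 °C), so the alkoxide is protonated as it forms and no chloride is released, giving 2-[(2S)-1-(acetyloxy)-3-chloro-2-hydroxypropan-2-yl]-5-{[(3-methylbutanoyl)oxy]methyl}phenyl (2Z)-2-methylbut-2-enoate F5. The one remaining CH2Cl is then closed by a halohydrin dehalogenase in neutral buffer, where the alkoxide exists only inside the active site. Because this is the arm that the step 7 variant leaves untouched, a family member of opposite or no arm preference from the same screening panel is used.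

Step 3. The hindered ortho-silyloxy aryl Grignard reagent may deprotonate the enolisable ketone instead of adding to it, or the magnesium alkoxide may close onto a CH2Cl arm before the quench. The fallback sets out from 3 (through its Grignard reagent 5) and comes back at 6. Reagent 5 is acylated with 2-chloro-N-methoxy-N-methylacetamide (THF, −20 → 0 °C; Weinreb ketone synthesis, NH4Cl work-up) to give 1-{2-(tert-butyldimethylsilyloxy)-4-[(tert-butyldimethylsilyloxy)methyl]phenyl}-2-chloroethan-1-one F6. Chloromethyllithium made in the flask from ICH2Cl and MeLi·LiBr (THF, −78 °C; AcOH quench at −78 °C) then adds to the ketone to give 6.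

Further compounds
F1 | step 7 | (4-bromo-3-hydroxyphenyl)methyl 3-methylbutanoate | CC(C)CC(=O)OCc1ccc(Br)c(O)c1
F2 | step 7 | 2-bromo-5-{[(3-methylbutanoyl)oxy]methyl}phenyl (2Z)-2-methylbut-2-enoate | C/C=C(/C)C(=O)Oc1cc(COC(=O)CC(C)C)ccc1Br
F3 | step 7 | 2-(3-hydroxyprop-1-en-2-yl)-5-{[(3-methylbutanoyl)oxy]methyl}phenyl (2Z)-2-methylbut-2-enoate | C/C=C(/C)C(=O)Oc1cc(COC(=O)CC(C)C)ccc1C(=C)CO
F4 | step 7 | 2-[(2S)-2-(hydroxymethyl)oxiran-2-yl]-5-{[(3-methylbutanoyl)oxy]methyl}phenyl (2Z)-2-methylbut-2-enoate | C/C=C(/C)C(=O)Oc1cc(COC(=O)CC(C)C)ccc1[C@]1(CO)CO1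
F5 | step 8 | 2-[(2S)-1-(acetyloxy)-3-chloro-2-hydroxypropan-2-yl]-5-{[(3-methylbutanoyl)oxy]methyl}phenyl (2Z)-2-methylbut-2-enoate | C/C=C(/C)C(=O)Oc1cc(COC(=O)CC(C)C)ccc1[C@](O)(COC(C)=O)CCl
F6 | step 3 | 1-{2-(tert-butyldimethylsilyloxy)-4-[(tert-butyldimethylsilyloxy)methyl]phenyl}-2-chloroethan-1-one | CC(C)(C)[Si](C)(C)OCc1ccc(C(=O)CCl)c(O[Si](C)(C)C(C)(C)C)c1
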